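Two runs on different charges of free base, 0.059 M in the south-east and 0.13 M in the south-west, both keep 72.6% of their electrophile at 3.00 h, so for the flask, whose free base lies between them, I read both runs and work with the fraction left, not the fraction made.

| setting | south-east | south-west | north | flask |
|---|---|---|---|---|
| electrophile | 0.11 M | 0.11 M | 0.11 M | 0.11 M |
| nucleophile | 0.33 M | 0.33 M | 0.66 M | 0.330 M |
| free base | 0.059 M (fed, over 40 min) | 0.13 M (fed, over 40 min) | 0.088 M (fed, over 40 min) | 0.0880 M (fed, over 40 min) |
| remark | run made earlier | run made earlier | run made earlier |  |
| time |  |  |  | 5.0 h |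

| run | time / h | electrophile / % | target / % |
|---|---|---|---|
| south-east | 0.667 | 91.0 | 5.4 |
| south-east | 1.33 | 84.9 | 10.0 |
| south-east | 2.00 | 77.9 | 11.4 |
| south-east | 2.50 | 74.8 | 14.9 |
| south-east | 3.00 | 72.6 | 16.0 |
| south-west | 0.250 | 96.4 | 2.4 |
| south-west | 0.833 | 88.6 | 6.3 |
| south-west | 1.33 | 83.6 | 9.7 |
| south-west | 2.00 | 78.8 | 12.2 |
| south-west | 3.00 | 72.6 | 15.7 |
| north | 0.667 | 83.8 | 10.5 |
| north | 1.33 | 73.0 | 15.2 |
| north | 2.00 | 67.3 | 19.2 |
| north | 2.50 | 63.5 | 21.6 |
| north | 3.00 | 60.8 | 23.6 |

(each reading ± 0.5 percentage points)

- a reading or a percentage of target counts all its forms, free or not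
- what has gone from electrophile into another species counts as reacted, even if it can come back
- the earlier runs do not show how much of nucleophile is bound; that part of a forecast is a guess
- a reading of electrophile is of its free form alone

1. part of the electrophile that has reacted at 5.0 h
2. share of the unused nucleophile that is free and not bound as protonated nucleophile, at 5.0 h

I call the log-loss of a span the natural logarithm of the fraction left at its start over the fraction left at its end, divided by its length; it is a pseudo-first-order constant for the electrophile, except that here it drifts. In the first instants the south-west run shows a log-loss of 0.147 h⁻¹, and over the first 0.667 h the north run, with twice the nucleophile, shows 0.265 h⁻¹ against 0.141 h⁻¹ in the south-east run, so, since the north run's free base lies between those of the other two runs and those two keep the same electrophile at 3.00 h, the early loss goes with nucleophile. In the middle, from 0.667 h to 2.00 h, the south-east run has slowed to 0.117 h⁻¹. Over the last hour read, the south-east and south-west runs together give 0.0762 h⁻¹, and this late log-loss is about half the first value. By 3.00 h the south-east run has 11.4% of its charge in neither reading, so something unread is about to matter.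

Holding the late log-loss from 3.00 h to 5.0 h, I reckon 37.7% reacted in the flask, and I take that as high because the log-loss has fallen at each stage. The readings do not show how much nucleophile is bound, so a share free is a guess. The forecast, which is not my reckoning, gives 36% reacted (33% to 40%) and 97% free (88% to 100%), saying “so nucleophile stays nearly all free”.

The flask gives 34.6% reacted, inside the forecast's range, and 82.5% free, below it, under this scheme:

    2 nucleophile → self-condensation product (k = 0.493 M⁻¹ h⁻¹)
    electrophile + nucleophile → acid set free + target (k = 0.302 M⁻¹ h⁻¹)
    nucleophile + acid set free ⇌ protonated nucleophile, settled at all times (K = 305 M⁻¹)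
    acid set free + free base ⇌ salt of the base, settled at all times (K = 17.0 M⁻¹)
    target ⇌ isomer of the product (K = 0.460, k = 0.117 h⁻¹)
    electrophile + target ⇌ idle adduct, settled at all times (K = 23.0 M⁻¹)

At 5.00 h the flask holds 0.0224 M of protonated nucleophile against 0.00102 M of salt of the base, with 98.8% of its free base still unbound. From 2.50 h to 5.00 h the flask's log-loss is 0.0576 h⁻¹, below the 0.0762 h⁻¹ I held. The neighbour flask, charged with 0.044 M of electrophile instead of 0.11 M, has 68.0% left at 5.00 h, a log-loss over the whole span of 0.0771 h⁻¹ against 0.0849 h⁻¹ for this flask.

The earlier runs and the new flask stem from a simulated flask on assumed constants; scatter was added.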